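The numbers in the tables are simulated from invented constants; noise was put on by code.

The summer run and the winter run read alike at 6.00 h: target stands at 57% in both, and intermediate C at 43% and 47%. The summer run is flat from 2.50 h on, but in the winter run intermediate C still climbs from 40% to 47% between 2.50 h and 6.00 h.

| flask | solid substrate | remark | time |
|---|---|---|---|
| summer | 0.12 M | run made earlier |  |
| winter | 0.50 M | run made earlier |  |
| flask | 0.25 M |  | 10 h |

| run | time / h | solid substrate / % | target / % | intermediate C / % |
|---|---|---|---|---|
| summer | 0.500 | 1 | 27 | 6 |
| summer | 1.00 | 0 | 52 | 25 |
| summer | 2.50 | 1 | 56 | 42 |
| summer | 6.00 | 1 | 57 | 43 |
| winter | 0.500 | 70 | 5 | 1 |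
| winter | 1.00 | 42 | 24 | 6 |
| winter | 2.50 | 0 | 54 | 40 |
| winter | 6.00 | 1 | 57 | 47 |

(readings scatter by 2 percentage points)

- as a solid, counted per litre of solution: solid substrate
- the numbers in the tables scatter by 2 percentage points (one standard deviation)
- at the start none of the solid substrate is in solution
- what has only dissolved of solid substrate counts as not reacted
- the reaction counts as stopped when no species that holds the solid substrate changes by six tenths of a point or more over the second half of the time

- at 10 h, what has stopped the reaction, if anything has (for what has run out or reacted, a solid counts together with what of it has only dissolved) (all of the solid substrate has reacted / it is still moving / forward and back rates have come level)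
- part of the solid substrate that has turned into other species by 10 h (what has only dissolved does not count)
- the target standing at 10 h, as a percentage of the solid substrate charged
- the intermediate C standing at 10 h, as a percentage of the solid substrate charged

Three numbers could matter for the flask. The charge moves little: it rises 4.17-fold between the runs, yet target at 6.00 h reads 57% in the summer run and 57% in the winter run. The time moves little: target in the summer run goes from 56% to 57% between 2.50 h and 6.00 h, inside the scatter of 2 percentage points. The split does move the answer: the last readings give target 57.0% of the pair in the summer run and 54.8% in the winter run.

So the split has to be known well. Pooling the two flat readings of the summer run with the last reading of the winter run gives 0.776, the closing ratio, intermediate C over target at the end of a run; it is read as an equilibrium constant if the two interconvert. The winter run, with twice the charge of the flask, shows 0% solid substrate at 2.50 h, so the flask should be fully converted by 10 h. Its charge then divides into 56.3% target and 43.7% intermediate C.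

The forecast gives as end state "all of the solid substrate has reacted", with 100% conversion, 56.5% target and 43.5% intermediate C: “Nothing is left to react, so the substrate has simply run out”. The flask gives 100% conversion, 57.1% target and 42.9% intermediate C, and its end state is: all of the solid substrate has reacted.

    starting material → intermediate A (k = 0.0200 /s)
    intermediate A → intermediate B (k = 0.00100 /s)
    intermediate A → intermediate C (k = 5.50 × 10⁻⁵ /s)
    intermediate B → target (k = 0.00110 /s)
    target ⇌ intermediate C (K = 0.750, k = 5.00 × 10⁻⁴ /s)
    solid substrate ⇌ starting material, rate k6*(cs6 - [starting material]) while solid is left; crystals form when [starting material] > cs6 (solubility = 0.170 M, k = 4.80 × 10⁻⁴ /s)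

The closing ratio put target in the flask at 56.3%, against 57.1% found. Applied to the flask left until 2.5 h, it divides the pair into 56.1% target, against 57.4% found. The half-life of target by its forward loss to intermediate C alone, 0.39 h, is shorter than the 10 h of the flask. Going back in time, target in the flask has moved by 5 points at 1.27 h, and at 1.00 h it stands at 41.0%, with intermediate C at 17.6%.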